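The ten-membered carbocycle (C1–C10) is opened between C9 and C10. In the target the oxygenated C9 is allylic to the trisubstituted Z alkene C1=C10 and is attached directly to its methyl-substituted carbon C10, the pattern left by addition of an alkenylmetal to an aldehyde. The ring is therefore closed last by a chromium/nickel-mediated coupling of a C10 alkenyl iodide with a C9 aldehyde, which forms the C9–C10 bond, the macrocycle and the C9 carbinol centre at once. The cyclisation substrate already contains the cis-fused α-methylene-γ-lactone (ring O–C6–C7–C11–C12), the E C4=C5 alkene, both silylated hydroxyls at C7 and C8 and the Z iodoalkene.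

Key step: step 15

Remark on numbering: germacranolide numbering is used for all compounds, open-chain ones included. C1–C10 are the ring carbons (C14 = methyl on C10, C15 = methyl on C4), C11–C13 are the lactone carbons, and On is the oxygen on Cn.

Remark on the starting material: L-erythrulose is taken as the commercial (3S)-ketose (hydrate syrup).

Step 1
Reactants: 1 pent-4-yn-1-ol
Product: 2 pent-4-ynal
Conditions: (COCl)2, DMSO, CH2Cl2, −78 °C; Et3N, −78 → 0 °C; carried on as a CH2Cl2 solution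
Reagents that add atoms: none
Why: Swern oxidation (activated DMSO) stops cleanly at the aldehyde and does not touch the terminal alkyne.

Step 2
Reactants: 2 pent-4-ynal
Product: 3 (5Z)-6-iodohept-5-en-1-yne
Conditions: EtPPh3I, n-BuLi, THF, 0 °C; I2, −78 °C; NaN(SiMe3)2, −20 °C; then 2, −78 °C → rt
Reagents that add atoms: ethyltriphenylphosphonium iodide, CC[P+](c1ccccc1)(c1ccccc1)c1ccccc1.[I-]; iodine, II
Why: Wittig olefination with the non-stabilised α-iodo ylide (Stork–Zhao-type iodoalkylidenation) runs through the kinetically preferred cis-oxaphosphetane and should place iodine cis to the chain, giving the Z trisubstituted alkenyl iodide.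

Step 3
Reactants: 4 L-erythrulose
Product: 5 3,4-O-isopropylidene-L-erythrulose
Conditions: Me2C(OMe)2, acetone, p-TsOH (cat.), rt
Reagents that add atoms: 2,2-dimethoxypropane, COC(C)(C)OC
Why: Acid-catalysed acetal exchange (acetonide formation) closes the five-membered dioxolane on the vicinal 3,4-diol in preference to other modes and leaves the single stereocentre, the future C8, untouched.

Step 4
Reactants: 5 3,4-O-isopropylidene-L-erythrulose
Product: 6 1-[(4S)-2,2-dimethyl-1,3-dioxolan-4-yl]-2-(triethylsilyloxy)ethan-1-one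
Conditions: Et3SiCl, imidazole, CH2Cl2, 0 °C
Reagents that add atoms: chlorotriethylsilane, CC[Si](Cl)(CC)CC
Why: Standard silylation of the remaining primary hydroxyl (O6) installs a bulky, poorly coordinating silyl ether that is needed for the facial control of step 6 and for the direct oxidation of step 8.

Step 5
Reactants: 7 2-bromoprop-2-en-1-ol
Product: 8 1-{[(2-bromoprop-2-en-1-yl)oxy]methyl}-4-methoxybenzene
Conditions: NaH, THF, 0 °C; 4-MeOC6H4CH2Cl, Bu4NI (cat.), 0 °C → rt
Reagents that add atoms: 4-methoxybenzyl chloride, COc1ccc(CCl)cc1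
Why: Williamson etherification of the sodium alkoxide with the benzylic chloride gives a PMB ether that tolerates organolithium and organoaluminium reagents and is later removed oxidatively, orthogonally to silyl ethers and the acetonide.

Step 6
Reactants: 8 1-{[(2-bromoprop-2-en-1-yl)oxy]methyl}-4-methoxybenzene; 6 1-[(4S)-2,2-dimethyl-1,3-dioxolan-4-yl]-2-(triethylsilyloxy)ethan-1-one
Product: 11 (2R)-2-[(4S)-2,2-dimethyl-1,3-dioxolan-4-yl]-3-{[(4-methoxybenzyl)oxy]methyl}-1-(triethylsilyloxy)but-3-en-2-ol, via alkenyllithium 9 (not isolated), via alkenylmagnesium bromide 10 (not isolated)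
Conditions: 8, t-BuLi (2 equiv), Et2O, −78 °C; MgBr2·OEt2, −78 °C; then 6, Et2O/CH2Cl2, −78 → −40 °C; aq. NH4Cl
Reagents that add atoms: none
Why: Bromine–lithium exchange followed by transmetalation gives an alkenyl Grignard reagent that adds to the ketone under Cram-chelate control: magnesium bridges the carbonyl oxygen and the dioxolane oxygen on C8 (the O6 silyl ether does not compete), and attack from the face of H8, away from the dioxolane CH2, sets C7 with O7 anti to O8.

Step 7
Reactants: 11 (2R)-2-[(4S)-2,2-dimethyl-1,3-dioxolan-4-yl]-3-{[(4-methoxybenzyl)oxy]methyl}-1-(triethylsilyloxy)but-3-en-2-ol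
Product: 12 (4S)-4-[(2R)-3-{[(4-methoxybenzyl)oxy]methyl}-1,2-bis(triethylsilyloxy)but-3-en-2-yl]-2,2-dimethyl-1,3-dioxolane
Conditions: Et3SiOTf, 2,6-lutidine, CH2Cl2, −78 → 0 °C
Reagents that add atoms: triethylsilyl trifluoromethanesulfonate, CC[Si](CC)(CC)OS(=O)(=O)C(F)(F)F
Why: Silyl triflate silylation of the hindered tertiary alcohol turns O7 into a non-chelating substituent for step 9 and prevents α-ketol rearrangement of the aldehyde made in step 8.

Step 8
Reactants: 12 (4S)-4-[(2R)-3-{[(4-methoxybenzyl)oxy]methyl}-1,2-bis(triethylsilyloxy)but-3-en-2-yl]-2,2-dimethyl-1,3-dioxolane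
Product: 13 (2S)-2-[(4S)-2,2-dimethyl-1,3-dioxolan-4-yl]-3-{[(4-methoxybenzyl)oxy]methyl}-2-(triethylsilyloxy)but-3-enal
Conditions: (COCl)2, DMSO, CH2Cl2, −78 → −40 °C; Et3N, −78 → 0 °C
Reagents that add atoms: none
Why: Swern oxidation applied to a silyl ether: the primary triethylsilyl ether is cleaved by the chlorosulfonium reagent and oxidised in the same flask, whereas the tertiary silyl ether, the PMB ether and the acetonide are inert and the fully substituted α-carbon cannot epimerise.

Step 9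
Reactants: 3 (5Z)-6-iodohept-5-en-1-yne; 13 (2S)-2-[(4S)-2,2-dimethyl-1,3-dioxolan-4-yl]-3-{[(4-methoxybenzyl)oxy]methyl}-2-(triethylsilyloxy)but-3-enal
Product: 15 (3R,4S,5E,9Z)-3-[(4S)-2,2-dimethyl-1,3-dioxolan-4-yl]-10-iodo-2-{[(4-methoxybenzyl)oxy]methyl}-6-methyl-3-(triethylsilyloxy)undeca-1,5,9-trien-4-ol, via alkenylalane 14 (not isolated)
Conditions: 3, AlMe3 (2 equiv), Cp2ZrCl2 (0.25 equiv), CH2Cl2, 0 °C → rt; volatiles removed; then 13, CH2Cl2, −78 → −20 °C; aq. potassium sodium tartrate
Reagents that add atoms: trimethylaluminium, C[Al](C)C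
Why: Zirconium-catalysed carboalumination adds methyl and aluminium syn across the terminal alkyne with aluminium at the terminal carbon, and the E alkenylalane then transfers its alkenyl group with retention to the aldehyde (1,2-addition); C6 should be set by Felkin–Anh attack anti to the C7–OSi bond with the nucleophile passing the C8 methine, a sense that the 1,3-anti preference exerted by the C8 oxygen reinforces.

Step 10
Reactants: 15 (3R,4S,5E,9Z)-3-[(4S)-2,2-dimethyl-1,3-dioxolan-4-yl]-10-iodo-2-{[(4-methoxybenzyl)oxy]methyl}-6-methyl-3-(triethylsilyloxy)undeca-1,5,9-trien-4-ol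
Product: 16 (3R,4S,5E,9Z)-3-[(4S)-2,2-dimethyl-1,3-dioxolan-4-yl]-2-(hydroxymethyl)-10-iodo-6-methyl-3-(triethylsilyloxy)undeca-1,5,9-trien-4-ol
Conditions: DDQ, CH2Cl2/pH 7 phosphate buffer (10:1), 0 °C
Reagents that add atoms: none
Why: Oxidative PMB ether cleavage by DDQ (hydride abstraction from the electron-rich benzylic position, then hydrolysis of the oxocarbenium ion) is faster than oxidation of the hindered secondary allylic alcohol and spares the silyl ether, the acetonide, the alkenes and the alkenyl iodide.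

Step 11
Reactants: 16 (3R,4S,5E,9Z)-3-[(4S)-2,2-dimethyl-1,3-dioxolan-4-yl]-2-(hydroxymethyl)-10-iodo-6-methyl-3-(triethylsilyloxy)undeca-1,5,9-trien-4-ol
Product: 19 (4R,5S)-4-[(4S)-2,2-dimethyl-1,3-dioxolan-4-yl]-5-[(1E,5Z)-6-iodo-2-methylhepta-1,5-dien-1-yl]-3-methylidene-4-(triethylsilyloxy)oxolan-2-one, via hydroxy enal 17 (not isolated), via lactol 18 (not isolated)
Conditions: TEMPO (0.2 equiv), PhI(OAc)2 (3 equiv), CH2Cl2, rt
Reagents that add atoms: none
Why: Oxoammonium-mediated oxidative lactonisation of a 1,4-diol: the primary allylic alcohol is oxidised selectively, the enal is trapped by the C6 hydroxyl as a five-membered lactol and this is oxidised to the lactone, C6 keeping its configuration because no bond to it is broken.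

Step 12
Reactants: 19 (4R,5S)-4-[(4S)-2,2-dimethyl-1,3-dioxolan-4-yl]-5-[(1E,5Z)-6-iodo-2-methylhepta-1,5-dien-1-yl]-3-methylidene-4-(triethylsilyloxy)oxolan-2-one
Product: 20 (4S,5S)-4-[(1S)-1,2-dihydroxyethyl]-4-hydroxy-5-[(1E,5Z)-6-iodo-2-methylhepta-1,5-dien-1-yl]-3-methylideneoxolan-2-one
Conditions: p-TsOH·H2O (cat.), MeOH, rt; used at once in step 13
Reagents that add atoms: none
Why: Acid-catalysed transketalisation in methanol removes the terminal acetonide and solvolyses the tertiary triethylsilyl ether in one operation, under conditions too mild to ionise the allylic C6–O lactone bond or to open the lactone.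

Step 13
Reactants: 20 (4S,5S)-4-[(1S)-1,2-dihydroxyethyl]-4-hydroxy-5-[(1E,5Z)-6-iodo-2-methylhepta-1,5-dien-1-yl]-3-methylideneoxolan-2-one
Product: 21 (4R,5S)-4-[(1S)-1,2-bis(triethylsilyloxy)ethyl]-5-[(1E,5Z)-6-iodo-2-methylhepta-1,5-dien-1-yl]-3-methylidene-4-(triethylsilyloxy)oxolan-2-one
Conditions: Et3SiOTf (4 equiv), 2,6-lutidine, CH2Cl2, −78 → 0 °C
Reagents that add atoms: triethylsilyl trifluoromethanesulfonate, CC[Si](CC)(CC)OS(=O)(=O)C(F)(F)F
Why: Silyl triflate with a hindered pyridine base silylates the primary, the secondary and the tertiary hydroxyl alike and, unlike nucleophilic amine bases, does not add to the α-methylene lactone.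

Step 14
Reactants: 21 (4R,5S)-4-[(1S)-1,2-bis(triethylsilyloxy)ethyl]-5-[(1E,5Z)-6-iodo-2-methylhepta-1,5-dien-1-yl]-3-methylidene-4-(triethylsilyloxy)oxolan-2-one
Product: 22 (2R)-2-[(2S,3R)-2-[(1E,5Z)-6-iodo-2-methylhepta-1,5-dien-1-yl]-4-methylidene-5-oxo-3-(triethylsilyloxy)oxolan-3-yl]-2-(triethylsilyloxy)acetaldehyde
Conditions: (COCl)2, DMSO, CH2Cl2, −78 → −40 °C; Et3N, −78 → −20 °C
Reagents that add atoms: none
Why: Swern oxidation again cleaves and oxidises only the primary triethylsilyl ether, so the C9 aldehyde is unveiled while the O8 and O7 silyl ethers stay in place, the latter blocking retro-aldol cleavage; the low temperature keeps the C8 stereocentre from enolising.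

Step 15
Reactants: 22 (2R)-2-[(2S,3R)-2-[(1E,5Z)-6-iodo-2-methylhepta-1,5-dien-1-yl]-4-methylidene-5-oxo-3-(triethylsilyloxy)oxolan-3-yl]-2-(triethylsilyloxy)acetaldehyde
Product: 24 (6S,7R,8S,9R)-9-hydroxy-7,8-bis(triethylsilyloxy)germacra-1(10)Z,4E,11(13)-trien-12,6-olide, via alkenylchromium 23 (not isolated)
Conditions: CrCl2 (10 equiv), NiCl2 (0.1 equiv), degassed DMSO, rt, slow addition of 22 to a final 0.002 M; aqueous work-up
Reagents that add atoms: none
Why: CrCl2 reduces NiCl2 to zerovalent nickel, which inserts into the C10–I bond with retention of the Z geometry; transfer of the alkenyl group to trivalent chromium gives the alkenylchromium 23, which adds to the chromium-coordinated C9 aldehyde and, after hydrolysis of the chromium alkoxide, gives the allylic alcohol. The closest known reaction type is the intramolecular Nozaki–Hiyama–Kishi coupling of alkenyl iodides with aldehydes that closes medium and large carbocyclic allylic alcohols. The ten-membered ring closes in the 10-exo-trig mode (carbonyl oxygen outside the ring) under high dilution, and the Z C1=C10 alkene together with the cis-fused lactone, which holds C5 and C8 on the same face of the five-membered ring, turns the two chain ends toward each other. The new C9 stereocentre should be controlled by the neighbouring C8 silyloxy centre inside the cyclic transition state: the C8–O bond lies anti to the forming C9–C10 bond and, because C7 is tied to the nucleophile through the short tether, it sits beside the aldehyde hydrogen while the chromium-bound oxygen points outward, so the alkenyl carbon reaches the Re face and the 8,9-syn (9R) carbinol results. The step needs chemoselectivity for the aldehyde over the lactone carbonyl, the exocyclic enoate and the silyl ethers, which the low basicity and the aldehyde preference of alkenylchromium reagents provide, and it needs O7 to stay silylated so that neither retro-aldol cleavage nor β-elimination of the aldehyde can intervene.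

Step 16
Reactants: 24 (6S,7R,8S,9R)-9-hydroxy-7,8-bis(triethylsilyloxy)germacra-1(10)Z,4E,11(13)-trien-12,6-olide; 25 angelic acid
Product: 27 (6S,7R,8S,9R)-9-[(2Z)-2-methylbut-2-enoyloxy]-7,8-bis(triethylsilyloxy)germacra-1(10)Z,4E,11(13)-trien-12,6-olide, via mixed anhydride 26 (not isolated)
Conditions: 25, 2,4,6-Cl3C6H2COCl, Et3N, toluene, rt; then 24, toluene, 75 °C
Reagents that add atoms: none
Why: Yamaguchi esterification: the hindered secondary allylic alcohol attacks the angeloyl carbonyl of the preformed mixed anhydride (the aroyl carbonyl is shielded by its two ortho chlorines), and running the acylation without a nucleophilic catalyst suppresses Z-to-E isomerisation to the tiglate.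

Step 17
Reactants: 27 (6S,7R,8S,9R)-9-[(2Z)-2-methylbut-2-enoyloxy]-7,8-bis(triethylsilyloxy)germacra-1(10)Z,4E,11(13)-trien-12,6-olide
Product: 28 (6S,7S,8S,9R)-9-[(2Z)-2-methylbut-2-enoyloxy]-7,8-dihydroxygermacra-1(10)Z,4E,11(13)-trien-12,6-olide
Conditions: HF·pyridine, pyridine, THF, 0 °C → rt
Reagents that add atoms: none
Why: Fluoride-mediated desilylation with pyridine-buffered HF·pyridine cleaves both Si–O bonds without the basic conditions that would invite acyl migration from O9 to O8, translactonisation or conjugate addition, and without acid strong enough for transannular cyclisation of the 1(10),4-diene.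

Compound list
1 | pent-4-yn-1-ol | C#CCCCO | starting material
2 | pent-4-ynal | C#CCCC=O | intermediate
3 | (5Z)-6-iodohept-5-en-1-yne | C#CCC/C=C(/C)I | intermediate
4 | L-erythrulose, (3S)-1,3,4-trihydroxybutan-2-one | OCC(=O)[C@@H](O)CO | starting material
5 | 3,4-O-isopropylidene-L-erythrulose, 1-[(4S)-2,2-dimethyl-1,3-dioxolan-4-yl]-2-hydroxyethan-1-one | OCC(=O)[C@@H]1COC(C)(C)O1 | intermediate
6 | 1-[(4S)-2,2-dimethyl-1,3-dioxolan-4-yl]-2-(triethylsilyloxy)ethan-1-one | CC[Si](CC)(CC)OCC(=O)[C@@H]1COC(C)(C)O1 | intermediate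
7 | 2-bromoprop-2-en-1-ol | C=C(Br)CO | starting material
8 | 1-{[(2-bromoprop-2-en-1-yl)oxy]methyl}-4-methoxybenzene (2-bromoallyl PMB ether) | C=C(Br)COCc1ccc(OC)cc1 | intermediate
9 | {3-[(4-methoxybenzyl)oxy]prop-1-en-2-yl}lithium (formed in the flask) | [Li]C(=C)COCc1ccc(OC)cc1 | intermediate
10 | {3-[(4-methoxybenzyl)oxy]prop-1-en-2-yl}magnesium bromide (formed in the flask) | Br[Mg]C(=C)COCc1ccc(OC)cc1 | intermediate
11 | (2R)-2-[(4S)-2,2-dimethyl-1,3-dioxolan-4-yl]-3-{[(4-methoxybenzyl)oxy]methyl}-1-(triethylsilyloxy)but-3-en-2-ol | CC[Si](CC)(CC)OC[C@](O)(C(=C)COCc1ccc(OC)cc1)[C@@H]1COC(C)(C)O1 | intermediate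
12 | (4S)-4-[(2R)-3-{[(4-methoxybenzyl)oxy]methyl}-1,2-bis(triethylsilyloxy)but-3-en-2-yl]-2,2-dimethyl-1,3-dioxolane | CC[Si](CC)(CC)OC[C@](O[Si](CC)(CC)CC)(C(=C)COCc1ccc(OC)cc1)[C@@H]1COC(C)(C)O1 | intermediate
13 | (2S)-2-[(4S)-2,2-dimethyl-1,3-dioxolan-4-yl]-3-{[(4-methoxybenzyl)oxy]methyl}-2-(triethylsilyloxy)but-3-enal | O=C[C@](O[Si](CC)(CC)CC)(C(=C)COCc1ccc(OC)cc1)[C@@H]1COC(C)(C)O1 | intermediate
14 | [(1E,5Z)-6-iodo-2-methylhepta-1,5-dien-1-yl]dimethylalane (formed in the flask) | C[Al](C)/C=C(\C)CC/C=C(/C)I | intermediate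
15 | (3R,4S,5E,9Z)-3-[(4S)-2,2-dimethyl-1,3-dioxolan-4-yl]-10-iodo-2-{[(4-methoxybenzyl)oxy]methyl}-6-methyl-3-(triethylsilyloxy)undeca-1,5,9-trien-4-ol | O[C@@H](/C=C(\C)CC/C=C(/C)I)[C@](O[Si](CC)(CC)CC)(C(=C)COCc1ccc(OC)cc1)[C@@H]1COC(C)(C)O1 | intermediate
16 | (3R,4S,5E,9Z)-3-[(4S)-2,2-dimethyl-1,3-dioxolan-4-yl]-2-(hydroxymethyl)-10-iodo-6-methyl-3-(triethylsilyloxy)undeca-1,5,9-trien-4-ol | O[C@@H](/C=C(\C)CC/C=C(/C)I)[C@](O[Si](CC)(CC)CC)(C(=C)CO)[C@@H]1COC(C)(C)O1 | intermediate
17 | (3R,4S,5E,9Z)-3-[(4S)-2,2-dimethyl-1,3-dioxolan-4-yl]-4-hydroxy-10-iodo-6-methyl-2-methylidene-3-(triethylsilyloxy)undeca-5,9-dienal (formed in the flask) | O[C@@H](/C=C(\C)CC/C=C(/C)I)[C@](O[Si](CC)(CC)CC)(C(=C)C=O)[C@@H]1COC(C)(C)O1 | intermediate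
18 | (4R,5S)-4-[(4S)-2,2-dimethyl-1,3-dioxolan-4-yl]-5-[(1E,5Z)-6-iodo-2-methylhepta-1,5-dien-1-yl]-3-methylidene-4-(triethylsilyloxy)oxolan-2-ol, either configuration at C12 (formed in the flask) | C=C1C(O)O[C@@H](/C=C(\C)CC/C=C(/C)I)[C@@]1(O[Si](CC)(CC)CC)[C@@H]2COC(C)(C)O2 | intermediate
19 | (4R,5S)-4-[(4S)-2,2-dimethyl-1,3-dioxolan-4-yl]-5-[(1E,5Z)-6-iodo-2-methylhepta-1,5-dien-1-yl]-3-methylidene-4-(triethylsilyloxy)oxolan-2-one | C=C1C(=O)O[C@@H](/C=C(\C)CC/C=C(/C)I)[C@@]1(O[Si](CC)(CC)CC)[C@@H]2COC(C)(C)O2 | intermediate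
20 | (4S,5S)-4-[(1S)-1,2-dihydroxyethyl]-4-hydroxy-5-[(1E,5Z)-6-iodo-2-methylhepta-1,5-dien-1-yl]-3-methylideneoxolan-2-one | C=C1C(=O)O[C@@H](/C=C(\C)CC/C=C(/C)I)[C@@]1(O)[C@@H](O)CO | intermediate
21 | (4R,5S)-4-[(1S)-1,2-bis(triethylsilyloxy)ethyl]-5-[(1E,5Z)-6-iodo-2-methylhepta-1,5-dien-1-yl]-3-methylidene-4-(triethylsilyloxy)oxolan-2-one | C=C1C(=O)O[C@@H](/C=C(\C)CC/C=C(/C)I)[C@@]1(O[Si](CC)(CC)CC)[C@@H](O[Si](CC)(CC)CC)CO[Si](CC)(CC)CC | intermediate
22 | (2R)-2-[(2S,3R)-2-[(1E,5Z)-6-iodo-2-methylhepta-1,5-dien-1-yl]-4-methylidene-5-oxo-3-(triethylsilyloxy)oxolan-3-yl]-2-(triethylsilyloxy)acetaldehyde (cyclisation precursor) | C=C1C(=O)O[C@@H](/C=C(\C)CC/C=C(/C)I)[C@@]1(O[Si](CC)(CC)CC)[C@@H](O[Si](CC)(CC)CC)C=O | intermediate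
23 | C10 dichlorochromium derivative of 22, iodine replaced by CrCl2 with the Z geometry kept (formed in the flask) | C=C1C(=O)O[C@@H](/C=C(\C)CC/C=C(/C)[Cr](Cl)Cl)[C@@]1(O[Si](CC)(CC)CC)[C@@H](O[Si](CC)(CC)CC)C=O | intermediate
24 | (6S,7R,8S,9R)-9-hydroxy-7,8-bis(triethylsilyloxy)germacra-1(10)Z,4E,11(13)-trien-12,6-olide | C=C1C(=O)O[C@H]2/C=C(\C)CC/C=C(/C)[C@@H](O)[C@H](O[Si](CC)(CC)CC)[C@@]12O[Si](CC)(CC)CC | intermediate
25 | angelic acid, (2Z)-2-methylbut-2-enoic acid | C/C=C(/C)C(=O)O | starting material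
26 | (2Z)-2-methylbut-2-enoic 2,4,6-trichlorobenzoic anhydride (formed in the flask) | C/C=C(/C)C(=O)OC(=O)c1c(Cl)cc(Cl)cc1Cl | intermediate
27 | (6S,7R,8S,9R)-9-[(2Z)-2-methylbut-2-enoyloxy]-7,8-bis(triethylsilyloxy)germacra-1(10)Z,4E,11(13)-trien-12,6-olide | C=C1C(=O)O[C@H]2/C=C(\C)CC/C=C(/C)[C@@H](OC(=O)/C(C)=C\C)[C@H](O[Si](CC)(CC)CC)[C@@]12O[Si](CC)(CC)CC | intermediate
28 | (6S,7S,8S,9R)-9-[(2Z)-2-methylbut-2-enoyloxy]-7,8-dihydroxygermacra-1(10)Z,4E,11(13)-trien-12,6-olide (CNP0303917.1) | C=C1C(=O)O[C@H]2/C=C(\C)CC/C=C(/C)[C@@H](OC(=O)/C(C)=C\C)[C@H](O)[C@@]12O | target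

Total step count: 17.
Longest linear sequence: 14 steps (steps 3, 4 and 6 to 17, from L-erythrulose).

Steps most likely to fail

Step 15 (ring closure). The medium-ring closure competes with reduction of the C–I bond and with oligomerisation. Above all, the alkenyl group may attack the opposite (Si) face of the aldehyde, in a Felkin-type arrangement with C7 beside the carbonyl oxygen, so that C9 is formed with the wrong configuration. Fallback: it sets out from 22 and no longer asks the ring closure to control C9. The cyclisation is run as above and the C9 epimer, (6S,7R,8S,9S)-9-hydroxy-7,8-bis(triethylsilyloxy)germacra-1(10)Z,4E,11(13)-trien-12,6-olide F1 (alone or mixed with 24), is oxidised with Dess–Martin periodinane (NaHCO3, CH2Cl2, 0 °C) to the ring ketone (6S,7R,8R)-9-oxo-7,8-bis(triethylsilyloxy)germacra-1(10)Z,4E,11(13)-trien-12,6-olide F2. A 1,2-selective Luche reduction (NaBH4, CeCl3·7H2O, MeOH, −78 °C) then sets C9 by hydride addition to an α-silyloxy ketone, for which the Felkin–Anh arrangement (C8–O anti to the hydride, H8 next to C10) leads to the 8,9-syn alcohol. The route is rejoined at 24.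

Step 9 (alkenylalane addition). The two carbon substituents on the quaternary C7 (C8 and C11) are similar in size, so the facial selectivity of the alkenyl transfer at C6 may be low or reversed; the hindered aldehyde may also react slowly. Fallback: it sets out from 3 and 13 and sets C6 by hydride delivery instead of by C–C bond formation. The addition is run as above and the C6 epimer, (3R,4R,5E,9Z)-3-[(4S)-2,2-dimethyl-1,3-dioxolan-4-yl]-10-iodo-2-{[(4-methoxybenzyl)oxy]methyl}-6-methyl-3-(triethylsilyloxy)undeca-1,5,9-trien-4-ol F3 (alone or mixed with 15), is oxidised with Dess–Martin periodinane to the dienone (3S,5E,9Z)-3-[(4S)-2,2-dimethyl-1,3-dioxolan-4-yl]-10-iodo-2-{[(4-methoxybenzyl)oxy]methyl}-6-methyl-3-(triethylsilyloxy)undeca-1,5,9-trien-4-one F4. Luche reduction (NaBH4, CeCl3·7H2O, MeOH, −78 °C) of this α-silyloxy ketone passes through the same arrangement about C6–C7 that favoured F3, but with hydride and alkenyl group exchanged, and therefore gives the 6S alcohol. The route is rejoined at 15.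

Step 16 (angeloylation). Acylation of the hindered C9 hydroxyl, flanked by the C8 silyl ether and the C10 methyl, may be slow, and under forcing conditions the Z double bond of the acyl donor may isomerise to the E (tigloyl) form. Fallback: it sets out from 24 and builds the angeloyl double bond on the substrate. Acylation with 2-[bis(2,2,2-trifluoroethoxy)phosphoryl]propanoic acid (DCC, DMAP, CH2Cl2) gives (6S,7R,8S,9R)-9-{2-[bis(2,2,2-trifluoroethoxy)phosphoryl]propanoyloxy}-7,8-bis(triethylsilyloxy)germacra-1(10)Z,4E,11(13)-trien-12,6-olide F5, which has no double bond that could isomerise. A Z-selective Still–Gennari olefination (KN(SiMe3)2, 18-crown-6, THF, −78 °C; acetaldehyde) then forms the (2Z)-2-methylbut-2-enoate. The route is rejoined at 27.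

Further compounds
F1 | step 15 | (6S,7R,8S,9S)-9-hydroxy-7,8-bis(triethylsilyloxy)germacra-1(10)Z,4E,11(13)-trien-12,6-olide | C=C1C(=O)O[C@H]2/C=C(\C)CC/C=C(/C)[C@H](O)[C@H](O[Si](CC)(CC)CC)[C@@]12O[Si](CC)(CC)CC
F2 | step 15 | (6S,7R,8R)-9-oxo-7,8-bis(triethylsilyloxy)germacra-1(10)Z,4E,11(13)-trien-12,6-olide | C=C1C(=O)O[C@H]2/C=C(\C)CC/C=C(/C)C(=O)[C@H](O[Si](CC)(CC)CC)[C@@]12O[Si](CC)(CC)CC
F3 | step 9 | (3R,4R,5E,9Z)-3-[(4S)-2,2-dimethyl-1,3-dioxolan-4-yl]-10-iodo-2-{[(4-methoxybenzyl)oxy]methyl}-6-methyl-3-(triethylsilyloxy)undeca-1,5,9-trien-4-ol | O[C@H](/C=C(\C)CC/C=C(/C)I)[C@](O[Si](CC)(CC)CC)(C(=C)COCc1ccc(OC)cc1)[C@@H]1COC(C)(C)O1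
F4 | step 9 | (3S,5E,9Z)-3-[(4S)-2,2-dimethyl-1,3-dioxolan-4-yl]-10-iodo-2-{[(4-methoxybenzyl)oxy]methyl}-6-methyl-3-(triethylsilyloxy)undeca-1,5,9-trien-4-one | O=C(/C=C(\C)CC/C=C(/C)I)[C@](O[Si](CC)(CC)CC)(C(=C)COCc1ccc(OC)cc1)[C@@H]1COC(C)(C)O1
F5 | step 16 | (6S,7R,8S,9R)-9-{2-[bis(2,2,2-trifluoroethoxy)phosphoryl]propanoyloxy}-7,8-bis(triethylsilyloxy)germacra-1(10)Z,4E,11(13)-trien-12,6-olide, both configurations at the phosphonate α-carbon | C=C1C(=O)O[C@H]2/C=C(\C)CC/C=C(/C)[C@@H](OC(=O)C(C)P(=O)(OCC(F)(F)F)OCC(F)(F)F)[C@H](O[Si](CC)(CC)CC)[C@@]12O[Si](CC)(CC)CC
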